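**Strategy.** Everything rests on forming ring B last and de novo. The 2,6-dimethoxyphenol unit has C3'–OH between C2'–OMe and C4'–OMe, C6'–H opposite, and carbon groups on C1' and C5'. It is read as a carbon monoxide (C3') inserted between a methoxycarbene carbon (C2') and a methoxyvinyl terminus (C4'). One photochemical operation on a pentacarbonylchromium dienyl(methoxy)carbene forges C2'–C3' and C3'–C4', closes the ring and delivers the free 3'-OH already differentiated from both methyl ethers. The precursor is a (Z)-dienylcarbene complex carrying the enantiopure 7-silyloxychroman on C1' and the reverse prenyl group on C5', assembled by Suzuki coupling of a syn-bromoborated 3-ethynylchroman with an iodo enol ether.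

Key step: step 16

Remark: chroman atoms are O1, C2, C3, C4, C4a–C8a; ring B atoms are C1'–C6', with C1' bonded to chroman C3.
Remark: the 7-hydroxyl is carried as its triisopropylsilyl ether, which must survive the aqueous base of step 14 and the alkyllithiums of steps 8 and 15.
Remark: the methoxyvinyl bond (C4'=C5') is carried as an E/Z mixture from compound 17 onwards and is drawn without a descriptor, because C4' becomes sp3 and then aromatic in step 16.
Remark: the spatial arrangement at chroman C3 is the same in every compound; only the CIP descriptor changes with the substituent, so the (3R)-acid 7 corresponds to the (3S)-target.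
Remark: intermediates 25 and 26 form in the coordination sphere of chromium and are drawn metal-free.

Step 1
Reactants: 1 2,4-dihydroxybenzaldehyde; 2 methyl acrylate
Product: 3 methyl 7-hydroxy-2H-chromene-3-carboxylate
Conditions: DABCO (1.0 equiv), methyl acrylate (3 equiv), CHCl3/H2O, rt to 40 °C
Reagents that add atoms: none
Why: DABCO-mediated oxa-Michael/aldol condensation (Baylis–Hillman-type annulation of a salicylaldehyde with an acrylate): the 2-hydroxyl adds to the acrylate β-carbon, the ester enolate closes onto the aldehyde to form the pyran ring and water is lost, while the 4-hydroxyl has no electrophile within reach and stays free.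

Step 2
Reactants: 3 methyl 7-hydroxy-2H-chromene-3-carboxylate
Product: 4 7-hydroxy-2H-chromene-3-carboxylic acid
Conditions: LiOH (4 equiv), THF/H2O, rt; then aq. HCl to pH 2
Reagents that add atoms: lithium hydroxide, [Li+].[OH-]
Why: Saponification of a methyl ester, which the chromene alkene and the allylic aryl ether should tolerate, the phenolate being reprotonated on acidification.

Step 3
Reactants: 4 7-hydroxy-2H-chromene-3-carboxylic acid
Product: 6 7-(triisopropylsilyloxy)-2H-chromene-3-carboxylic acid, via silyl ester 5 (not isolated)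
Conditions: TIPSCl (2.3 equiv), imidazole (5 equiv), DMF, rt; then AcOH/THF/H2O, rt
Reagents that add atoms: triisopropylsilyl chloride, CC(C)[Si](Cl)(C(C)C)C(C)C
Why: Silylation of both phenol and acid followed by selective hydrolysis of the much more labile silyl ester under mild acid should leave only the aryl silyl ether.

Step 4
Reactants: 6 7-(triisopropylsilyloxy)-2H-chromene-3-carboxylic acid
Product: 7 (3R)-7-(triisopropylsilyloxy)chroman-3-carboxylic acid
Conditions: Ru(OAc)2[(S)-H8-BINAP] (1 mol %), H2 (10 bar), MeOH, 25 °C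
Reagents that add atoms: none
Why: Carboxylate-directed asymmetric hydrogenation of a trisubstituted α,β-unsaturated acid (Noyori-type ruthenium diphosphine catalysis), in which the chelated carboxylate lets the ligand dictate the face of hydrogen delivery to C3; the (S)-ligand is expected by analogy with (E)-2-alkyl-2-alkenoic acids to give the (R)-acid, which is to be confirmed on a trial scale, the (R)-ligand being used if the sense proves opposite.

Step 5
Reactants: 7 (3R)-7-(triisopropylsilyloxy)chroman-3-carboxylic acid
Product: 8 [(3S)-7-(triisopropylsilyloxy)chroman-3-yl]methanol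
Conditions: BH3·SMe2 (2 equiv), THF, 0 °C to rt; MeOH quench, aqueous work-up
Reagents that add atoms: none
Why: Borane reduction of a carboxylic acid through the acyloxyborane is chemoselective and should leave the aryl silyl ether and the stereocentre untouched.

Step 6
Reactants: 8 [(3S)-7-(triisopropylsilyloxy)chroman-3-yl]methanol
Product: 9 (3R)-7-(triisopropylsilyloxy)chroman-3-carbaldehyde
Conditions: TEMPO (10 mol %), PhI(OAc)2 (1.1 equiv), CH2Cl2, rt; crude aldehyde used at once
Reagents that add atoms: none
Why: Oxoammonium (TEMPO) oxidation stops at the aldehyde under base-free conditions, so the α-stereocentre, which lies β to the aryloxy group and would be at risk of epimerisation or retro-oxa-Michael opening under base, should be preserved.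

Step 7
Reactants: 9 (3R)-7-(triisopropylsilyloxy)chroman-3-carbaldehyde
Product: 10 (3S)-3-(2,2-dibromoethenyl)-7-(triisopropylsilyloxy)chroman
Conditions: CBr4 (2 equiv), PPh3 (4 equiv), CH2Cl2, 0 °C (ylide preformed), then 9, −20 to 0 °C
Reagents that add atoms: carbon tetrabromide, BrC(Br)(Br)Br
Why: Corey–Fuchs dibromo-olefination, in which the weakly basic ylide Ph3P=CBr2 should undergo the Wittig reaction with the aldehyde faster than it enolises it.

Step 8
Reactants: 10 (3S)-3-(2,2-dibromoethenyl)-7-(triisopropylsilyloxy)chroman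
Product: 12 (3S)-3-ethynyl-7-(triisopropylsilyloxy)chroman, via lithium acetylide 11 (not isolated)
Conditions: n-BuLi (2.2 equiv), THF, −78 °C; then H2O
Reagents that add atoms: none
Why: Second stage of the Corey–Fuchs sequence (bromine–lithium exchange, Fritsch–Buttenberg–Wiechell 1,2-shift, deprotonation to the acetylide, protonation on quench), during which the propargylic C3–H is not acidic enough to be removed at −78 °C.

Step 9
Reactants: 12 (3S)-3-ethynyl-7-(triisopropylsilyloxy)chroman
Product: 13 9-{(Z)-2-bromo-2-[(3R)-7-(triisopropylsilyloxy)chroman-3-yl]ethenyl}-9-borabicyclo[3.3.1]nonane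
Conditions: B-bromo-9-BBN (1.05 equiv), CH2Cl2, 0 °C to rt; volatiles removed, residue taken up in THF and used crude
Reagents that add atoms: B-bromo-9-borabicyclo[3.3.1]nonane, BrB1C2CCCC1CCC2
Why: Haloboration of a terminal alkyne is a syn, Markovnikov addition (boron on the terminal carbon, bromine on the internal carbon), which fixes bromine and boron cis and thereby the later cis relation of C2' and C5'.

Step 10
Reactants: 14 methyl 3,3-dimethylpent-4-enoate
Product: 15 3,3-dimethylpent-4-enal
Conditions: i-Bu2AlH (1.05 equiv), CH2Cl2, −78 °C; aq. potassium sodium tartrate work-up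
Reagents that add atoms: none
Why: Half-reduction of a methyl ester with i-Bu2AlH, whose tetrahedral aluminium hemiacetal is stable at −78 °C and releases the aldehyde only on work-up.

Step 11
Reactants: 15 3,3-dimethylpent-4-enal
Product: 16 5,5-dimethoxy-3,3-dimethylpent-1-ene
Conditions: HC(OMe)3 (1.5 equiv), MeOH, TsOH·H2O (1 mol %), rt; NaHCO3 quench
Reagents that add atoms: trimethyl orthoformate, COC(OC)OC; methanol, CO
Why: Acid-catalysed acetalisation driven to completion by the orthoformate as water scavenger.

Step 12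
Reactants: 16 5,5-dimethoxy-3,3-dimethylpent-1-ene
Product: 17 1-methoxy-3,3-dimethylpenta-1,4-diene (E/Z mixture)
Conditions: TMSOTf (1.1 equiv), i-Pr2NEt (1.3 equiv), CH2Cl2, −20 °C to rt
Reagents that add atoms: none
Why: Gassman-type elimination of methanol from an acetal, in which TMSOTf ionises the acetal to the oxocarbenium ion and the hindered amine removes a proton from the only β-position, the CH2 group.

Step 13
Reactants: 17 1-methoxy-3,3-dimethylpenta-1,4-diene (E/Z mixture)
Product: 19 2-iodo-1-methoxy-3,3-dimethylpenta-1,4-diene (E/Z mixture), via chloro iodo ether 18 (not isolated)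
Conditions: ICl (1.0 equiv), CH2Cl2, −78 °C; then DBU (1.5 equiv), −78 °C to rt
Reagents that add atoms: iodine monochloride, ClI
Why: Halogenation–dehydrohalogenation of an enol ether, in which ICl places iodine on the nucleophilic β-carbon and chloride on the oxocarbenium carbon far faster than it attacks the unactivated vinyl group, and the α-chloro ether then ionises and loses its single β-proton to DBU, leaving iodine on the future C5'.

Step 14
Reactants: 13 9-{(Z)-2-bromo-2-[(3R)-7-(triisopropylsilyloxy)chroman-3-yl]ethenyl}-9-borabicyclo[3.3.1]nonane; 19 2-iodo-1-methoxy-3,3-dimethylpenta-1,4-diene (E/Z mixture)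
Product: 20 (3R)-3-[(1Z)-1-bromo-3-(methoxymethylidene)-4,4-dimethylhexa-1,5-dien-1-yl]-7-(triisopropylsilyloxy)chroman
Conditions: PdCl2(dppf) (5 mol %), AsPh3 (10 mol %), K3PO4 (3 M aq, 3 equiv), THF, rt, degassed
Reagents that add atoms: none
Why: Suzuki–Miyaura coupling of a B-alkenyl-9-BBN with an alkenyl iodide, in which zerovalent palladium should insert into the C–I bond much faster than into the hindered internal C–Br bond at room temperature, the alkenyl group transfers from boron in preference to the bicyclic alkyl groups, and both alkene geometries are retained.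

Step 15
Reactants: 20 (3R)-3-[(1Z)-1-bromo-3-(methoxymethylidene)-4,4-dimethylhexa-1,5-dien-1-yl]-7-(triisopropylsilyloxy)chroman; 21 chromium hexacarbonyl
Product: 24 pentacarbonyl{(2Z)-1-methoxy-4-(methoxymethylidene)-5,5-dimethyl-2-[(3S)-7-(triisopropylsilyloxy)chroman-3-yl]hepta-2,6-dien-1-ylidene}chromium, via dienyllithium 22 (not isolated), via lithium acyl chromate 23 (not isolated)
Conditions: t-BuLi (2.0 equiv), THF/Et2O, −78 °C; Cr(CO)6 (1.05 equiv), −78 to 0 °C; solvent exchange to CH2Cl2; MeOTf (1.3 equiv), 0 °C
Reagents that add atoms: methyl trifluoromethanesulfonate, COS(=O)(=O)C(F)(F)F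
Why: Fischer carbene synthesis: bromine–lithium exchange with retention of alkene geometry at −78 °C, addition of the dienyllithium to a CO ligand of Cr(CO)6, and O-methylation of the acyl chromate with a hard methylating agent under anhydrous conditions that spare the enol ether.

Step 16
Reactants: 24 pentacarbonyl{(2Z)-1-methoxy-4-(methoxymethylidene)-5,5-dimethyl-2-[(3S)-7-(triisopropylsilyloxy)chroman-3-yl]hepta-2,6-dien-1-ylidene}chromium
Product: 27 2,6-dimethoxy-3-(2-methylbut-3-en-2-yl)-5-[(3S)-7-(triisopropylsilyloxy)chroman-3-yl]phenol, via chromium-bound ketene 25 (not isolated), via cyclohexadienone 26 (not isolated)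
Conditions: hν (medium-pressure Hg lamp, Pyrex filter), CO (1 atm), THF, 20 °C; then brief air exposure and filtration through silica
Reagents that add atoms: none
Why: Irradiation of the metal-to-ligand charge-transfer band moves a CO ligand onto the carbene carbon C2', giving the chromium-bound methoxy(dienyl)ketene 25 with the C2'–C3' bond in place. Because C2' and C5' are cis across C1'=C6', the ketene carbon C3' lies next to the enol ether carbon C4', and a six-electron disrotatory electrocyclisation (six-membered carbocycle, the only ring size this triene allows) forms C3'–C4' to give dienone 26, whose C4'–H then shifts to oxygen to give the phenol. The closest known reaction type is the photochemical benzannulation of chromium dienyl(alkoxy)carbene complexes to ortho-alkoxyphenols, the same ketene electrocyclisation that ends the Dötz benzannulation, applied here to an acyclic diene with a methoxy group on its terminus. No stereocentre is created, since the transient sp3 centre at C4' is erased on aromatisation and chroman C3 is not involved. The only selectivity needed is the cis relation of the carbene carbon and C5', fixed by the syn-bromoboration of step 9 and carried through steps 14 and 15; the electron-rich methoxyvinyl terminus matches the electrophilic ketene carbon, and the CO atmosphere should suppress CO-loss pathways such as cyclopropanation of the pendant vinyl group and return the metal as Cr(CO)6.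

Step 17
Reactants: 27 2,6-dimethoxy-3-(2-methylbut-3-en-2-yl)-5-[(3S)-7-(triisopropylsilyloxy)chroman-3-yl]phenol
Product: 28 (3S)-3-[3-hydroxy-2,4-dimethoxy-5-(2-methylbut-3-en-2-yl)phenyl]chroman-7-ol (CNP0305994.1)
Conditions: TBAF/AcOH (1:1, 1.5 equiv), THF, 0 °C to rt, under argon
Reagents that add atoms: none
Why: Fluoride-induced cleavage of the aryl silyl ether, buffered with acetic acid so that the electron-rich phenols are not left as air-sensitive phenolates; no other group in the molecule is fluoride-labile.

**Compound list**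

1 | 2,4-dihydroxybenzaldehyde | O=Cc1ccc(O)cc1O | starting material
2 | methyl acrylate | C=CC(=O)OC | starting material
3 | methyl 7-hydroxy-2H-chromene-3-carboxylate | COC(=O)C1=Cc2ccc(O)cc2OC1 | intermediate
4 | 7-hydroxy-2H-chromene-3-carboxylic acid | OC(=O)C1=Cc2ccc(O)cc2OC1 | intermediate
5 | triisopropylsilyl 7-(triisopropylsilyloxy)-2H-chromene-3-carboxylate | CC(C)[Si](C(C)C)(C(C)C)OC(=O)C1=Cc2ccc(O[Si](C(C)C)(C(C)C)C(C)C)cc2OC1 | intermediate
6 | 7-(triisopropylsilyloxy)-2H-chromene-3-carboxylic acid | OC(=O)C1=Cc2ccc(O[Si](C(C)C)(C(C)C)C(C)C)cc2OC1 | intermediate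
7 | (3R)-7-(triisopropylsilyloxy)chroman-3-carboxylic acid | OC(=O)[C@H]1COc2cc(O[Si](C(C)C)(C(C)C)C(C)C)ccc2C1 | intermediate
8 | [(3S)-7-(triisopropylsilyloxy)chroman-3-yl]methanol | OC[C@H]1COc2cc(O[Si](C(C)C)(C(C)C)C(C)C)ccc2C1 | intermediate
9 | (3R)-7-(triisopropylsilyloxy)chroman-3-carbaldehyde | O=C[C@H]1COc2cc(O[Si](C(C)C)(C(C)C)C(C)C)ccc2C1 | intermediate
10 | (3S)-3-(2,2-dibromoethenyl)-7-(triisopropylsilyloxy)chroman | BrC(Br)=C[C@H]1COc2cc(O[Si](C(C)C)(C(C)C)C(C)C)ccc2C1 | intermediate
11 | lithium acetylide of alkyne 12 | [Li]C#C[C@H]1COc2cc(O[Si](C(C)C)(C(C)C)C(C)C)ccc2C1 | intermediate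
12 | (3S)-3-ethynyl-7-(triisopropylsilyloxy)chroman | C#C[C@H]1COc2cc(O[Si](C(C)C)(C(C)C)C(C)C)ccc2C1 | intermediate
13 | 9-{(Z)-2-bromo-2-[(3R)-7-(triisopropylsilyloxy)chroman-3-yl]ethenyl}-9-borabicyclo[3.3.1]nonane (Br and B cis) | Br/C(=C\B1C2CCCC1CCC2)[C@H]3COc4cc(O[Si](C(C)C)(C(C)C)C(C)C)ccc4C3 | intermediate
14 | methyl 3,3-dimethylpent-4-enoate | C=CC(C)(C)CC(=O)OC | starting material
15 | 3,3-dimethylpent-4-enal | C=CC(C)(C)CC=O | intermediate
16 | 5,5-dimethoxy-3,3-dimethylpent-1-ene | C=CC(C)(C)CC(OC)OC | intermediate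
17 | 1-methoxy-3,3-dimethylpenta-1,4-diene (E/Z mixture) | COC=CC(C)(C)C=C | intermediate
18 | 5-chloro-4-iodo-5-methoxy-3,3-dimethylpent-1-ene (diastereomer mixture) | COC(Cl)C(I)C(C)(C)C=C | intermediate
19 | 2-iodo-1-methoxy-3,3-dimethylpenta-1,4-diene (E/Z mixture) | COC=C(I)C(C)(C)C=C | intermediate
20 | (3R)-3-[(1Z)-1-bromo-3-(methoxymethylidene)-4,4-dimethylhexa-1,5-dien-1-yl]-7-(triisopropylsilyloxy)chroman (Br cis to C3 of the chain; enol ether E/Z mixture) | COC=C(C(C)(C)C=C)/C=C(\Br)[C@H]1COc2cc(O[Si](C(C)C)(C(C)C)C(C)C)ccc2C1 | intermediate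
21 | chromium hexacarbonyl | O=C=[Cr](=C=O)(=C=O)(=C=O)(=C=O)=C=O | starting material
22 | dienyllithium: 20 with lithium in place of bromine (Li cis to C3 of the chain; chroman C3 is S by CIP) | COC=C(C(C)(C)C=C)/C=C(\[Li])[C@H]1COc2cc(O[Si](C(C)C)(C(C)C)C(C)C)ccc2C1 | intermediate
23 | lithium pentacarbonyl(dienylacyl)chromate (acyl carbon cis to C5') | COC=C(C(C)(C)C=C)/C=C(\C(O[Li])=[Cr](=C=O)(=C=O)(=C=O)(=C=O)=C=O)[C@H]1COc2cc(O[Si](C(C)C)(C(C)C)C(C)C)ccc2C1 | intermediate
24 | pentacarbonyl{(2Z)-1-methoxy-4-(methoxymethylidene)-5,5-dimethyl-2-[(3S)-7-(triisopropylsilyloxy)chroman-3-yl]hepta-2,6-dien-1-ylidene}chromium | COC=C(C(C)(C)C=C)/C=C(\C(OC)=[Cr](=C=O)(=C=O)(=C=O)(=C=O)=C=O)[C@H]1COc2cc(O[Si](C(C)C)(C(C)C)C(C)C)ccc2C1 | intermediate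
25 | (3Z)-2-methoxy-5-(methoxymethylidene)-6,6-dimethyl-3-[(3S)-7-(triisopropylsilyloxy)chroman-3-yl]octa-1,3,7-trien-1-one (ketene, chromium-bound in step 16) | COC=C(C(C)(C)C=C)/C=C(\C(OC)=C=O)[C@H]1COc2cc(O[Si](C(C)C)(C(C)C)C(C)C)ccc2C1 | intermediate
26 | 2,6-dimethoxy-5-(2-methylbut-3-en-2-yl)-3-[(3S)-7-(triisopropylsilyloxy)chroman-3-yl]cyclohexa-2,4-dien-1-one (both C6 epimers) | COC1C(=O)C(OC)=C([C@H]2COc3cc(O[Si](C(C)C)(C(C)C)C(C)C)ccc3C2)C=C1C(C)(C)C=C | intermediate
27 | 2,6-dimethoxy-3-(2-methylbut-3-en-2-yl)-5-[(3S)-7-(triisopropylsilyloxy)chroman-3-yl]phenol | C=CC(C)(C)c1cc([C@H]2COc3cc(O[Si](C(C)C)(C(C)C)C(C)C)ccc3C2)c(OC)c(O)c1OC | intermediate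
28 | (3S)-3-[3-hydroxy-2,4-dimethoxy-5-(2-methylbut-3-en-2-yl)phenyl]chroman-7-ol | C=CC(C)(C)c1cc([C@H]2COc3cc(O)ccc3C2)c(OC)c(O)c1OC | target

**Step count.** Total: 17 steps. Longest linear sequence: 13 steps (steps 1–9, then 14–17); the iodo enol ether branch is steps 10–13.

**Steps most likely to fail**

1. Step 14. Palladium may insert into the C–Br bond of borane 13 or of product 20 and cause self-coupling, or the boron ate complex may lose bromide and boron and revert to the alkyne. The fallback sets out from alkyne 12 and comes back at dienyllithium 22, hence at carbene complex 24, bypassing bromo diene 20. Syn-distannylation of 12 with Me3SnSnMe3 and Pd(PPh3)4 (THF, 65 °C) should give (3R)-3-[(Z)-1,2-bis(trimethylstannyl)ethenyl]-7-(triisopropylsilyloxy)chroman F1. Stille coupling of its less hindered terminal tin with iodide 19 (Pd2(dba)3, AsPh3, CuI, NMP, rt) should give (3R)-3-[(1Z)-3-(methoxymethylidene)-4,4-dimethyl-1-(trimethylstannyl)hexa-1,5-dien-1-yl]-7-(triisopropylsilyloxy)chroman F2, with tin cis to C5'. Tin–lithium exchange with MeLi (THF, −78 °C) then gives 22, which is carried to 23 and 24 as in step 15. No halide is present on the nucleophile, so the chemoselectivity problem disappears.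

2. Step 16. Light may isomerise the C1'=C6' bond, or CO loss may lead to cyclopropanation of the pendant vinyl group or five-membered ring closure in place of CO insertion. The fallback sets out from bromo diene 20 and comes back at ketene 25 (now metal-free), hence at silyl ether 27, using only thermal ketene chemistry.
   - Dienyllithium 22 (t-BuLi, −78 °C) is added to ethyl glyoxylate to give ethyl (3Z)-2-hydroxy-5-(methoxymethylidene)-6,6-dimethyl-3-[(3S)-7-(triisopropylsilyloxy)chroman-3-yl]octa-3,7-dienoate F3.
   - O-Methylation (MeI, Ag2O, CH2Cl2) gives the 2-methoxy ester F4.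
   - Saponification (LiOH, THF/H2O, 0 °C) gives the 2-methoxy acid F5.
   - 1-Chloro-N,N,2-trimethylprop-1-en-1-amine (CH2Cl2, 0 °C) converts it under neutral conditions into the acid chloride F6.
   - Et3N (toluene, 0 to 80 °C) dehydrochlorinates F6 to ketene 25, which should undergo the same 6π electrocyclisation to 26 and tautomerise to 27.

3. Step 13. The electrophile may attack the terminal vinyl group, the α-chloro ether may decompose before elimination, and the volatile product may be lost on isolation. The fallback sets out from enol ether 17 and comes back at iodo enol ether 19 by way of an isolable intermediate. Iodomethoxylation with NIS in MeOH/CH2Cl2 (−20 °C) should give the stable 4-iodo-5,5-dimethoxy-3,3-dimethylpent-1-ene F7, which can be purified. Elimination of methanol with TMSOTf/i-Pr2NEt (CH2Cl2, −20 °C to rt), the same acetal-to-enol-ether method as step 12, then gives 19.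

**Further compounds**

F1 | step 14 | (3R)-3-[(Z)-1,2-bis(trimethylstannyl)ethenyl]-7-(triisopropylsilyloxy)chroman | C[Sn](C)(C)/C=C(\[Sn](C)(C)C)[C@H]1COc2cc(O[Si](C(C)C)(C(C)C)C(C)C)ccc2C1
F2 | step 14 | (3R)-3-[(1Z)-3-(methoxymethylidene)-4,4-dimethyl-1-(trimethylstannyl)hexa-1,5-dien-1-yl]-7-(triisopropylsilyloxy)chroman | COC=C(C(C)(C)C=C)/C=C(\[Sn](C)(C)C)[C@H]1COc2cc(O[Si](C(C)C)(C(C)C)C(C)C)ccc2C1
F3 | step 16 | ethyl (3Z)-2-hydroxy-5-(methoxymethylidene)-6,6-dimethyl-3-[(3S)-7-(triisopropylsilyloxy)chroman-3-yl]octa-3,7-dienoate (C2 epimers) | CCOC(=O)C(O)/C(=C\C(=COC)C(C)(C)C=C)[C@H]1COc2cc(O[Si](C(C)C)(C(C)C)C(C)C)ccc2C1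
F4 | step 16 | ethyl (3Z)-2-methoxy-5-(methoxymethylidene)-6,6-dimethyl-3-[(3S)-7-(triisopropylsilyloxy)chroman-3-yl]octa-3,7-dienoate (C2 epimers) | CCOC(=O)C(OC)/C(=C\C(=COC)C(C)(C)C=C)[C@H]1COc2cc(O[Si](C(C)C)(C(C)C)C(C)C)ccc2C1
F5 | step 16 | (3Z)-2-methoxy-5-(methoxymethylidene)-6,6-dimethyl-3-[(3S)-7-(triisopropylsilyloxy)chroman-3-yl]octa-3,7-dienoic acid (C2 epimers) | OC(=O)C(OC)/C(=C\C(=COC)C(C)(C)C=C)[C@H]1COc2cc(O[Si](C(C)C)(C(C)C)C(C)C)ccc2C1
F6 | step 16 | (3Z)-2-methoxy-5-(methoxymethylidene)-6,6-dimethyl-3-[(3S)-7-(triisopropylsilyloxy)chroman-3-yl]octa-3,7-dienoyl chloride (C2 epimers) | ClC(=O)C(OC)/C(=C\C(=COC)C(C)(C)C=C)[C@H]1COc2cc(O[Si](C(C)C)(C(C)C)C(C)C)ccc2C1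
F7 | step 13 | 4-iodo-5,5-dimethoxy-3,3-dimethylpent-1-ene (racemic) | COC(OC)C(I)C(C)(C)C=C
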